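(The numbers were drawn at random within sensible limits; the rest is arithmetic.)

Beside this flask stands a neighbour, the same charge stopped at 12.5 s, so we want a reckoning that carries over in time, not a single number.

free monomer 0.84 M; protic impurity 0.0840 M; initiator 1.7 mM; stray impurity 1.2 mM; time 25 s

- whether the average number of monomer units in a chain (chains begun, living or dead) reaches 400 by 25 s (no / yes)
- average number of monomer units in a chain (chains begun, living or dead) at 25 s

- the average divides the monomer in chains by the number of chains begun, living and dead together
- run time (flask): 25 s

We ask what the end state must be, then how fast it comes, and we build the flask up step by step. Start with initiation and growth, every initiator beginning a chain: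

free monomer + initiator → living end + monomer in chains (k3 = 3.2 /M/s)

free monomer + living end → monomer in chains + living end, rate k1*[living end]*[free monomer] (k1 = 74 /M/s)

Living ends then hold steady, so free monomer falls in a pseudo-first-order way, and the length at 25 s is

473

Now add the stray impurity:

initiator + stray impurity → spent initiator (k4 = 56000 /M/s)

It takes initiator at 67.2 /s, faster than free monomer does at 2.69 /s, so we let it spend its own amount of initiator. Living ends become 0.0595 % of the monomer charge. Growth slows to a time constant of 27.0 s, but each chain gets more:

1015

Now the return step:

monomer in chains + living end → free monomer + living end, rate k5*[living end] as long as [monomer in chains] is above zero (k5 = 29 /s)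

Return and growth both scale with living ends, so they balance with 46.7 % of the charge left free, and the approach keeps the same time constant:

541

Last comes the protic impurity:

protic impurity + free monomer → quenched substrate (k2 = 1.6 /M/s)

At 1.34 /s it outruns the approach at 0.0370 /s, so we strike 10.0 % of the charge at the outset. That leaves room for 43.3 % of the charge to enter chains. Room over living ends, 728 units a chain, is the ceiling length, and the length climbs toward it:

439

Does it pass 400? We say yes.

The forecast says yes and 438, between 415 and 460, less than ours, on the ground that “The remaining monomer then relaxes toward the ceiling concentration”.

The flask gives yes and 438, reaching 400 at 21.6 s. In this flask the protic impurity took free monomer early, with 4.65 % of its charge left at 2.50 s and quenched substrate at 10.0 % of the monomer charge by 12.5 s, while growth and return ran on with 5.00 × 10⁻⁴ M of living end. At 250 s this flask holds monomer in chains at 43.4 % of the charge, against our room of 43.3 %. For the neighbour stopped at 12.5 s, the ceiling length gives 270, and that run gave 268.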